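**Retrosynthetic overview**

1. Target ⇐ cyclopentadienyl diol 36 (MnO2 oxidation, tautomerisation). The five-membered ring is closed last, by intramolecular aldol condensation of an ester dienolate onto a ring ketone (33 → 35).
2. The carbocyclic seven-membered ring bridging piperidine and cycloheptanone ⇐ intramolecular nitronate Michael addition to a dienone (30 → 31), then Nef reaction. The acrylate arm ⇐ Suzuki coupling at an α-iodoenone (23 + 26).
3. Piperidine ⇐ partial reduction of the γ-lactam carbonyl and Mannich closure by a side-chain methyl ketone (18 → 21); the new ketone is homologated to CHO.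
4. Pyrrolidine (as γ-lactam) and cycloheptenone ⇐ Buchner ring expansion of N-(4-methoxybenzyl) 2-diazopropanamide 8. The strategy rests on the cycloheptenone ring: its quaternary carbon (CH3; bonded to the pyrrolidine N–CH carbon, the ring-fusion CH and a fulvene carbon) and its ketone carbon, three ring bonds away on the fulvene side, are a 4-methoxyphenyl ring enlarged by one carbene carbon inserted between C-ipso and C-ortho.
5. Ring order: γ-lactam and seven-membered ketone ring together (step 6), piperidine (step 14), bridging seven-membered ring (step 22), five-membered fulvene ring (step 24).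

Key step: step 6

Assumption: the sense of induction of Rh2(S-PTTL)4 at the quaternary carbon is taken as drawn; if it proves opposite, the enantiomeric catalyst Rh2(R-PTTL)4 is used with no other change.

**Route**

Step 1
Reactants: 1 methyl (S)-3-hydroxy-2-methylpropanoate
Product: 2 methyl (S)-3-(tert-butyldimethylsilyloxy)-2-methylpropanoate
Conditions: TBSCl, imidazole, CH2Cl2, 0 °C to rt
Reagents that add atoms: tert-butyldimethylsilyl chloride, CC(C)(C)[Si](C)(C)Cl
Why: Imidazole-promoted silylation of the primary alcohol should proceed without touching the α-stereocentre.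

Step 2
Reactants: 2 methyl (S)-3-(tert-butyldimethylsilyloxy)-2-methylpropanoate; 3 4-methoxybenzylamine
Product: 4 (S)-3-(tert-butyldimethylsilyloxy)-N-(4-methoxybenzyl)-2-methylpropanamide
Conditions: AlMe3, toluene, 0 °C to 80 °C
Reagents that add atoms: none
Why: Weinreb aminolysis: the dimethylaluminium amide of 3 attacks the ester under non-enolising conditions, so the stereocentre should be kept.

Step 3
Reactants: 4 (S)-3-(tert-butyldimethylsilyloxy)-N-(4-methoxybenzyl)-2-methylpropanamide
Product: 5 (R)-3-(tert-butyldimethylsilyloxy)-N-(4-methoxybenzyl)-2-methylpropan-1-amine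
Conditions: LiAlH4, THF, reflux
Reagents that add atoms: none
Why: Hydride reduction of the secondary amide to the secondary amine; the silyl ether should survive LiAlH4 (the descriptor changes to R only through CIP priorities).

Step 4
Reactants: 5 (R)-3-(tert-butyldimethylsilyloxy)-N-(4-methoxybenzyl)-2-methylpropan-1-amine; 6 ethyl 2-methyl-3-oxobutanoate
Product: 7 N-[(R)-3-(tert-butyldimethylsilyloxy)-2-methylpropyl]-N-(4-methoxybenzyl)-2-methyl-3-oxobutanamide
Conditions: DMAP (cat.), toluene, reflux, removal of EtOH
Reagents that add atoms: none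
Why: Thermal aminolysis of the β-keto ester (through the acylketene, DMAP-assisted) should give the β-keto amide; the epimeric centre between the carbonyls is removed in step 5.

Step 5
Reactants: 7 N-[(R)-3-(tert-butyldimethylsilyloxy)-2-methylpropyl]-N-(4-methoxybenzyl)-2-methyl-3-oxobutanamide
Product: 8 N-[(R)-3-(tert-butyldimethylsilyloxy)-2-methylpropyl]-2-diazo-N-(4-methoxybenzyl)propanamide
Conditions: 4-acetamidobenzenesulfonyl azide, DBU, MeCN, 0 °C to rt
Reagents that add atoms: 4-acetamidobenzenesulfonyl azide, CC(=O)Nc1ccc(cc1)S(=O)(=O)N=[N+]=[N-]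
Why: Regitz deacylative diazo transfer: the enolate adds to the sulfonyl azide and the adduct collapses with loss of the acetyl group as the N-acetyl sulfonamide.

Step 6
Reactants: 8 N-[(R)-3-(tert-butyldimethylsilyloxy)-2-methylpropyl]-2-diazo-N-(4-methoxybenzyl)propanamide
Product: 10 (8aR)-2-[(R)-3-(tert-butyldimethylsilyloxy)-2-methylpropyl]-6-methoxy-8a-methyl-3,8a-dihydrocyclohepta[c]pyrrol-1(2H)-one, via norcaradiene 9 (not isolated)
Conditions: Rh2(S-PTTL)4 (dirhodium tetrakis[(S)-N-phthaloyl-tert-leucinate], 1 mol %), CH2Cl2, −40 °C to 0 °C, slow addition of 8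
Reagents that add atoms: none
Why: The dirhodium carboxylate expels N2 from 8 to give an electrophilic rhodium carbene whose carbon adds to the ipso–ortho π bond of the electron-rich anisyl ring (intramolecular arene cyclopropanation, the Buchner reaction known for N-benzyl α-diazoamides), giving norcaradiene 9. The γ-lactam closes in this addition by 5-exo attack of the tethered carbene carbon on C-ipso, and the seven-membered ring then forms by thermal disrotatory 6π electrocyclic opening of the cyclopropane bond between C-ipso and C-ortho. The only new stereocentre is the quaternary methyl carbon; it is set by the face of the carbene carbon that the chiral phthalimido-carboxylate ligands expose to the arene (catalyst control), and the remote (R) centre of the side chain makes the minor epimer a separable diastereomer. Regioselectivity is fixed by symmetry, since both ortho carbons are equivalent and the para methoxy carbon must end as the enol ether carbon three bonds from the carbene carbon. The step needs chemoselectivity for arene addition over 1,2-hydride shift and over C–H insertion into the N-alkyl chain or the benzylic CH2; the bulky carboxylate ligands at low temperature, the methyl group with only primary β-hydrogens, the electron-rich ring and the inductive deactivation of the chain C–H bonds by the silyloxy group should secure it.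

Step 7
Reactants: 10 (8aR)-2-[(R)-3-(tert-butyldimethylsilyloxy)-2-methylpropyl]-6-methoxy-8a-methyl-3,8a-dihydrocyclohepta[c]pyrrol-1(2H)-one
Product: 12 cis-fused cross-conjugated dienone alcohol 2-[(R)-3-hydroxy-2-methylpropyl]-8a-methyl-3,3a-dihydrocyclohepta[c]pyrrole-1,6(2H,8aH)-dione, via unconjugated dienone silyl ether 11 (not isolated)
Conditions: 2 M aq. HCl, THF, 45 °C
Reagents that add atoms: water, O
Why: Acid hydrolysis of the enol ether gives the β,γ-unsaturated ketone 11, which conjugates to the cross-conjugated dienone while the silyl ether is cleaved; the ring-fusion CH is γ to the dienone and should settle by vinylogous epimerisation at the cis-fused γ-lactam (H cis to the angular methyl), as cis-fused five-membered lactones and lactams do at a dienone γ-position.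

Step 8
Reactants: 12 cis-fused cross-conjugated dienone alcohol
Product: 13 cis-fused enone alcohol 2-[(R)-3-hydroxy-2-methylpropyl]-8a-methyl-3,3a,4,5-tetrahydrocyclohepta[c]pyrrole-1,6(2H,8aH)-dione
Conditions: [(Ph3P)CuH]6 (0.35 equiv), H2O (5 equiv), benzene–THF, rt
Reagents that add atoms: none
Why: Stryker conjugate reduction: the copper hydride should add to the enone β-carbon next to the ring-fusion CH and leave the enone whose β-carbon is neopentyl (next to the quaternary carbon); the ring-fusion centre can no longer epimerise afterwards.

Step 9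
Reactants: 13 cis-fused enone alcohol
Product: 14 α-iodoenone alcohol (7-iodo derivative of 13)
Conditions: I2, pyridine, CH2Cl2, rt
Reagents that add atoms: iodine, II
Why: Johnson α-iodination (reversible pyridine addition to the β-carbon, iodination of the enolate, elimination of pyridine), a sequence known to work on enones with a quaternary γ-carbon.

Step 10
Reactants: 14 α-iodoenone alcohol
Product: 15 iodo ketal alcohol (spiro-1,3-dioxolane at the ring ketone carbon of 14)
Conditions: ethylene glycol, TsOH·H2O (cat.), benzene, reflux, Dean–Stark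
Reagents that add atoms: ethylene glycol, OCCO
Why: Acid-catalysed ketalisation of the 2-iodoenone (as in the classical 2-halo-2-cycloalkenone ketals); the double bond cannot migrate because the γ-carbon is quaternary.

Step 11
Reactants: 15 iodo ketal alcohol
Product: 16 iodo ketal aldehyde (N-[(R)-2-methyl-3-oxopropyl] lactam)
Conditions: Dess–Martin periodinane, NaHCO3, CH2Cl2, rt
Reagents that add atoms: none
Why: Buffered Dess–Martin oxidation of the primary alcohol; the aldehyde is used crude to limit epimerisation of the α-methyl centre (which is in any case corrected thermodynamically after step 14).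

Step 12
Reactants: 16 iodo ketal aldehyde
Product: 17 iodo ketal carbinol (N-[(R)-3-hydroxy-2-methylbutyl] lactam, both carbinol epimers)
Conditions: MeMgBr, THF, −78 °C
Reagents that add atoms: methylmagnesium bromide, C[Mg]Br
Why: Grignard addition to the aldehyde; the hindered lactam, the ketal and the vinyl iodide should not react at −78 °C, and the new carbinol centre is oxidised in step 13.

Step 13
Reactants: 17 iodo ketal carbinol
Product: 18 iodo ketal methyl ketone (N-[(R)-2-methyl-3-oxobutyl] lactam)
Conditions: Dess–Martin periodinane, NaHCO3, CH2Cl2, rt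
Reagents that add atoms: none
Why: Dess–Martin oxidation of the secondary alcohol to the methyl ketone that will serve as the Mannich donor.

Step 14
Reactants: 18 iodo ketal methyl ketone
Product: 21 tricyclic amino ketone (4-piperidinone fused to the pyrrolidine across N and the aminomethine carbon), via N,O-silyl acetal 19 (not isolated), via iminium trifluoroacetate 20 (not isolated)
Conditions: IrCl(CO)(PPh3)2 (2 mol %), (Me2HSi)2O, toluene, rt; then CF3CO2H, CH2Cl2, 0 °C to rt
Reagents that add atoms: none
Why: Iridium-catalysed hydrosilylation of the tertiary lactam (chemoselective over ketones) gives the N,O-silyl acetal, acid ionises it to the iminium ion, and the enol of the methyl ketone closes the piperidinone by intramolecular Mannich reaction (6-(enolendo)-endo-trig); attack anti to the angular methyl through a chair with the ring methyl equatorial should place the aminomethine H cis to the angular methyl, and the methyl-bearing carbon α to the new ketone equilibrates to the same equatorial (natural) configuration.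

Step 15
Reactants: 21 tricyclic amino ketone
Product: 22 methyl enol ether (exocyclic methoxymethylene at the former piperidinone carbonyl carbon, E/Z mixture)
Conditions: Ph3P(CH2OMe)Cl, KN(SiMe3)2, THF, 0 °C to rt
Reagents that add atoms: (methoxymethyl)triphenylphosphonium chloride, COC[P+](c1ccccc1)(c1ccccc1)c1ccccc1.[Cl-]
Why: Wittig methoxymethylenation of the only free ketone (the ring ketone is masked as the ketal); N-alkyl 4-piperidinones are standard substrates.

Step 16
Reactants: 22 methyl enol ether
Product: 23 aldehyde iodoenone (4-formylpiperidine: CHO trans to the ring methyl, cis to the bond from the aminomethine carbon to the quaternary carbon; α-iodoenone restored)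
Conditions: 3 M aq. HCl, THF, rt
Reagents that add atoms: water, O
Why: Acid hydrolysis of the enol ether and of the dioxolane; axial protonation and acid-catalysed equilibration should both place the formyl group equatorial, which is the required configuration (any axial epimer cannot close the ring in step 22 and is removed there).

Step 17
Reactants: 24 4-(tert-butyldimethylsilyloxy)but-1-yne
Product: 25 methyl 5-(tert-butyldimethylsilyloxy)pent-2-ynoate
Conditions: nBuLi, THF, −78 °C; then ClCO2Me
Reagents that add atoms: methyl chloroformate, COC(=O)Cl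
Why: Acylation of the lithium acetylide with the chloroformate.

Step 18
Reactants: 25 methyl 5-(tert-butyldimethylsilyloxy)pent-2-ynoate
Product: 26 methyl (Z)-5-(tert-butyldimethylsilyloxy)-3-(4,4,5,5-tetramethyl-1,3,2-dioxaborolan-2-yl)pent-2-enoate
Conditions: B2pin2, CuCl (5 mol %), NaOtBu (10 mol %), Xantphos (5 mol %), MeOH, THF, rt
Reagents that add atoms: bis(pinacolato)diboron, CC1(C)OB(OC1(C)C)B1OC(C)(C)C(C)(C)O1
Why: Copper-catalysed β-borylation of the ynoate (syn borylcupration, protonation by methanol) should give the β-boryl acrylate with boron trans to the ester.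

Step 19
Reactants: 23 aldehyde iodoenone; 26 methyl (Z)-5-(tert-butyldimethylsilyloxy)-3-(pinacolboryl)pent-2-enoate
Product: 27 aldehyde dienone ester (α-carbon of the enone bonded to C-3 of the (E)-acrylate arm)
Conditions: PdCl2(dppf) (dppf = 1,1'-bis(diphenylphosphino)ferrocene, 5 mol %), K3PO4, DMF–H2O, 40 °C
Reagents that add atoms: none
Why: Suzuki–Miyaura coupling of the α-iodoenone with the alkenylboronate, with retention of the alkene geometry; it makes the enone β-carbon the terminus of both an enone and a dienoate.

Step 20
Reactants: 28 nitromethane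
Product: 29 tert-butyldimethylsilyl methanenitronate
Conditions: LiN(iPr)2, THF, −78 °C; then TBSCl
Reagents that add atoms: tert-butyldimethylsilyl chloride, CC(C)(C)[Si](C)(C)Cl
Why: O-silylation of lithium methanenitronate gives the silyl nitronate.

Step 21
Reactants: 27 aldehyde dienone ester; 29 tert-butyldimethylsilyl methanenitronate
Product: 30 silylated nitroaldol (side chain CH(OTBS)CH2NO2 on the piperidine, both epimers at the silyloxy carbon)
Conditions: Bu4NF (cat.), THF, −78 °C
Reagents that add atoms: none
Why: Fluoride-catalysed silyl nitronate addition to the aldehyde (Henry reaction with silyl transfer) gives the protected nitroaldol directly and leaves no free nitronate that could add to the dienone; the new carbinol centre becomes the enol carbon later.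

Step 22
Reactants: 30 silylated nitroaldol
Product: 31 tetracyclic nitro ketone (new seven-membered ring; mixture at the nitro, silyloxy and two newly sp3 ring carbons)
Conditions: DBU, MeCN, 0 °C to rt
Reagents that add atoms: none
Why: Intramolecular nitro-Michael addition (7-exo-trig): the nitronate carbon adds to the enone β-carbon next to the quaternary carbon; only the epimer with the side chain cis to the bond from the aminomethine carbon to the quaternary carbon can reach it, and all stereocentres created here are erased later.

Step 23
Reactants: 31 tetracyclic nitro ketone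
Product: 33 tetracyclic 1,4-diketone (α-silyloxy ketone in the new ring), via sodium nitronate 32 (not isolated)
Conditions: NaOMe, MeOH, 0 °C; then TiCl3, NH4OAc, H2O, rt
Reagents that add atoms: water, O
Why: McMurry reductive Nef reaction: TiCl3 reduces the nitronate to the imine, which hydrolyses at buffered pH to the ketone, without affecting ester, ketone, amine or silyl ethers.

Step 24
Reactants: 33 tetracyclic 1,4-diketone
Product: 35 cyclopentadiene bis(silyl ether), via aldol adduct 34 (not isolated)
Conditions: DBU, MeCN, 50 °C
Reagents that add atoms: none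
Why: Intramolecular aldol condensation: deprotonation between the ring ketone and the acrylate gives a dienolate whose ester α-carbon adds to the new ketone (5-(enolexo)-exo-trig), and E1cB loss of water gives the cyclopentadiene, so the correct oxidation level is reached without a dehydrogenation.

Step 25
Reactants: 35 cyclopentadiene bis(silyl ether)
Product: 36 cyclopentadienyl diol
Conditions: HF·pyridine, THF, 0 °C to rt
Reagents that add atoms: none
Why: Fluoride cleavage of both silyl ethers under mildly acidic conditions that the ester and the amine tolerate.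

Step 26
Reactants: 36 cyclopentadienyl diol
Product: 38 target, via triketone tautomer 37 (not isolated)
Conditions: MnO2, CH2Cl2, rt
Reagents that add atoms: none
Why: MnO2 oxidises only the secondary alcohol allylic to the cyclopentadiene (the primary homoallylic alcohol is not activated), and the resulting acylcyclopentadiene should tautomerise to the hydrogen-bonded hydroxyfulvene.

**Compound list**

1 | methyl (S)-3-hydroxy-2-methylpropanoate | C[C@@H](CO)C(=O)OC | starting material
2 | methyl (S)-3-(tert-butyldimethylsilyloxy)-2-methylpropanoate | C[C@@H](CO[Si](C)(C)C(C)(C)C)C(=O)OC | intermediate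
3 | 4-methoxybenzylamine | NCc1ccc(OC)cc1 | starting material
4 | (S)-3-(tert-butyldimethylsilyloxy)-N-(4-methoxybenzyl)-2-methylpropanamide | C[C@@H](CO[Si](C)(C)C(C)(C)C)C(=O)NCc1ccc(OC)cc1 | intermediate
5 | (R)-3-(tert-butyldimethylsilyloxy)-N-(4-methoxybenzyl)-2-methylpropan-1-amine | C[C@@H](CO[Si](C)(C)C(C)(C)C)CNCc1ccc(OC)cc1 | intermediate
6 | ethyl 2-methyl-3-oxobutanoate | CCOC(=O)C(C)C(C)=O | starting material
7 | N-[(R)-3-(tert-butyldimethylsilyloxy)-2-methylpropyl]-N-(4-methoxybenzyl)-2-methyl-3-oxobutanamide (both epimers at C-2 of the butanamide) | CC(=O)C(C)C(=O)N(Cc1ccc(OC)cc1)C[C@@H](C)CO[Si](C)(C)C(C)(C)C | intermediate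
8 | N-[(R)-3-(tert-butyldimethylsilyloxy)-2-methylpropyl]-2-diazo-N-(4-methoxybenzyl)propanamide | CC(=[N+]=[N-])C(=O)N(Cc1ccc(OC)cc1)C[C@@H](C)CO[Si](C)(C)C(C)(C)C | intermediate
9 | norcaradiene: cyclopropane fused to the 4-methoxycyclohexa-1,3-diene and to the N-alkyl γ-lactam, methyl on the cyclopropane carbon α to the lactam carbonyl and cis to the diene ring | COC1=C[C@@H]2[C@@]3(C)C(=O)N(C[C@@H](C)CO[Si](C)(C)C(C)(C)C)C[C@@]23C=C1 | intermediate
10 | (8aR)-2-[(R)-3-(tert-butyldimethylsilyloxy)-2-methylpropyl]-6-methoxy-8a-methyl-3,8a-dihydrocyclohepta[c]pyrrol-1(2H)-one | COC1=CC=C2CN(C[C@@H](C)CO[Si](C)(C)C(C)(C)C)C(=O)[C@]2(C)C=C1 | intermediate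
11 | unconjugated dienone silyl ether: lactam with C3a=C4 and C7=C8 double bonds and C-6 ketone, quaternary carbon as in 10 | C[C@@H](CO[Si](C)(C)C(C)(C)C)CN1CC2=CCC(=O)C=C[C@@]2(C)C1=O | intermediate
12 | 2-[(R)-3-hydroxy-2-methylpropyl]-8a-methyl-3,3a-dihydrocyclohepta[c]pyrrole-1,6(2H,8aH)-dione, cis-fused (3a-H and 8a-CH3 on the same face), quaternary carbon as in 10 | C[C@@H](CO)CN1C[C@H]2C=CC(=O)C=C[C@@]2(C)C1=O | intermediate
13 | 2-[(R)-3-hydroxy-2-methylpropyl]-8a-methyl-3,3a,4,5-tetrahydrocyclohepta[c]pyrrole-1,6(2H,8aH)-dione, cis-fused, C7=C8 enone | C[C@@H](CO)CN1C[C@H]2CCC(=O)C=C[C@@]2(C)C1=O | intermediate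
14 | 7-iodo derivative of 13 (α-iodoenone) | C[C@@H](CO)CN1C[C@H]2CCC(=O)C(I)=C[C@@]2(C)C1=O | intermediate
15 | ethylene ketal of 14 (spiro-1,3-dioxolane at C-6, vinyl iodide at C-7) | C[C@@H](CO)CN1C[C@H]2CCC3(OCCO3)C(I)=C[C@@]2(C)C1=O | intermediate
16 | aldehyde from 15: N-[(R)-2-methyl-3-oxopropyl] lactam | C[C@@H](C=O)CN1C[C@H]2CCC3(OCCO3)C(I)=C[C@@]2(C)C1=O | intermediate
17 | carbinol from 16: N-[(R)-3-hydroxy-2-methylbutyl] lactam, both carbinol epimers | C[C@@H](C(C)O)CN1C[C@H]2CCC3(OCCO3)C(I)=C[C@@]2(C)C1=O | intermediate
18 | methyl ketone: N-[(R)-2-methyl-3-oxobutyl] lactam | C[C@@H](C(C)=O)CN1C[C@H]2CCC3(OCCO3)C(I)=C[C@@]2(C)C1=O | intermediate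
19 | N,O-silyl acetal of 18 (lactam carbonyl reduced to CH–O–SiMe2–O–SiMe2H, both epimers) | C[C@@H](C(C)=O)CN1C[C@H]2CCC3(OCCO3)C(I)=C[C@@]2(C)C1O[Si](C)(C)O[SiH](C)C | intermediate
20 | cyclic iminium trifluoroacetate (N=CH next to the quaternary carbon) carrying the methyl ketone side chain | C[C@@H](C(C)=O)C[N+]1C[C@H]2CCC3(OCCO3)C(I)=C[C@@]2(C)C=1.[O-]C(=O)C(F)(F)F | intermediate
21 | tricyclic amino ketone: 4-piperidinone fused to the pyrrolidine across N and the aminomethine carbon; aminomethine H cis to the angular methyl; 3-methyl of the piperidinone equatorial, trans to the bond from the aminomethine carbon to the quaternary carbon; iodo-cycloheptene ketal retained | C[C@@H]1CN2C[C@H]3CCC4(OCCO4)C(I)=C[C@@]3(C)[C@H]2CC1=O | intermediate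
22 | methyl enol ether of 21 (exocyclic C=CH–OMe at the former ketone carbon, E/Z mixture) | C[C@@H]1CN2C[C@H]3CCC4(OCCO4)C(I)=C[C@@]3(C)[C@H]2CC1=COC | intermediate
23 | aldehyde iodoenone: 4-formyl-3-methylpiperidine ring (CHO trans to CH3, cis to the bond to the quaternary carbon), α-iodocycloheptenone | C[C@@H]1CN2C[C@H]3CCC(=O)C(I)=C[C@@]3(C)[C@H]2C[C@H]1C=O | intermediate
24 | 4-(tert-butyldimethylsilyloxy)but-1-yne | C#CCCO[Si](C)(C)C(C)(C)C | starting material
25 | methyl 5-(tert-butyldimethylsilyloxy)pent-2-ynoate | COC(=O)C#CCCO[Si](C)(C)C(C)(C)C | intermediate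
26 | methyl (Z)-5-(tert-butyldimethylsilyloxy)-3-(4,4,5,5-tetramethyl-1,3,2-dioxaborolan-2-yl)pent-2-enoate | COC(=O)/C=C(/B1OC(C)(C)C(C)(C)O1)CCO[Si](C)(C)C(C)(C)C | intermediate
27 | aldehyde dienone ester: 23 with iodine replaced by the (E)-1-(2-silyloxyethyl)-2-(methoxycarbonyl)vinyl arm | C[C@@H]1CN2C[C@H]3CCC(=O)C(/C(CCO[Si](C)(C)C(C)(C)C)=C/C(=O)OC)=C[C@@]3(C)[C@H]2C[C@H]1C=O | intermediate
28 | nitromethane | C[N+](=O)[O-] | starting material
29 | tert-butyldimethylsilyl methanenitronate | C=[N+]([O-])O[Si](C)(C)C(C)(C)C | intermediate
30 | silylated nitroaldol: 27 with CHO converted to CH(OTBS)CH2NO2 (both epimers at the silyloxy carbon) | C[C@@H]1CN2C[C@H]3CCC(=O)C(/C(CCO[Si](C)(C)C(C)(C)C)=C/C(=O)OC)=C[C@@]3(C)[C@H]2C[C@H]1C(O[Si](C)(C)C(C)(C)C)C[N+](=O)[O-] | intermediate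
31 | tetracyclic nitro ketone: nitro-bearing carbon bonded to the former enone β-carbon, closing the seven-membered carbocycle; acrylate arm on the ketone α-carbon; mixture at the nitro, silyloxy and two new sp3 ring carbons, arm alkene geometry not defined | [O-][N+](=O)C1C(O[Si](C)(C)C(C)(C)C)[C@@H]2C[C@H]3N(C[C@@H](CCC(=O)C4C(CCO[Si](C)(C)C(C)(C)C)=CC(=O)OC)[C@@]3(C)C14)C[C@H]2C | intermediate
32 | sodium nitronate of 31 | [Na+].[O-][N+]([O-])=C1C(O[Si](C)(C)C(C)(C)C)[C@@H]2C[C@H]3N(C[C@@H](CCC(=O)C4C(CCO[Si](C)(C)C(C)(C)C)=CC(=O)OC)[C@@]3(C)C14)C[C@H]2C | intermediate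
33 | tetracyclic 1,4-diketone: nitro carbon of 31 converted to C=O (α-silyloxy ketone) | O=C1C(O[Si](C)(C)C(C)(C)C)[C@@H]2C[C@H]3N(C[C@@H](CCC(=O)C4C(CCO[Si](C)(C)C(C)(C)C)=CC(=O)OC)[C@@]3(C)C14)C[C@H]2C | intermediate
34 | aldol adduct: cyclopentene with tertiary OH at the former ketone carbon and CH(CO2Me) next to it | COC(=O)C1C2(O)C(O[Si](C)(C)C(C)(C)C)[C@@H]3C[C@H]4N(C[C@@H](CCC(=O)C5=C1CCO[Si](C)(C)C(C)(C)C)[C@@]4(C)C25)C[C@H]3C | intermediate
35 | cyclopentadiene bis(silyl ether): pentacyclic skeleton, ring diene conjugated with ketone and ester, sp3 ring CH next to the quaternary carbon, CH(OTBS) in the bridging ring (epimers) | COC(=O)C1=C2C(O[Si](C)(C)C(C)(C)C)[C@@H]3C[C@H]4N(C[C@@H](CCC(=O)C5=C1CCO[Si](C)(C)C(C)(C)C)[C@@]4(C)C25)C[C@H]3C | intermediate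
36 | cyclopentadienyl diol (35 with both silyl groups removed) | COC(=O)C1=C2C(O)[C@@H]3C[C@H]4N(C[C@@H](CCC(=O)C5=C1CCO)[C@@]4(C)C25)C[C@H]3C | intermediate
37 | triketone tautomer (36 with the secondary alcohol oxidised to the ketone) | COC(=O)C1=C2C(=O)[C@@H]3C[C@H]4N(C[C@@H](CCC(=O)C5=C1CCO)[C@@]4(C)C25)C[C@H]3C | intermediate
38 | target | COC(=O)C1=C(CCO)C2=C3C1=C(O)[C@@H]1C[C@H]4N(C[C@@H](CCC2=O)[C@@]34C)C[C@H]1C | target

**Step count and risks**

Total: 26 steps. Longest linear sequence: 23 steps (steps 1–16, 19, 21–26 from 1).

Steps most likely to fail: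

Step 6. The methyl-substituted carbene may undergo 1,2-hydride shift to the acrylamide or insert into C–H bonds of the N-alkyl chain or the benzylic CH2 faster than it adds to the arene, and facial selection at the carbene carbon may be poor. The fallback makes the quaternary centre in two operations. It sets out from amine 5, which is acylated with N-succinimidyl diazoacetate (Et3N, THF) to diazoacetamide F1. This carbene has no β-hydrogen and belongs to the best-behaved Buchner class; Rh2(OAc)4 in CH2Cl2 should give the demethyl cycloheptatriene lactam F2. Deprotonation with LiN(iPr)2 (THF, −78 °C) at the carbon between the lactam carbonyl and the triene, then MeI, should give 10 together with its epimer at the quaternary carbon. The two are diastereomers because of the side-chain centre and are separated by chromatography; the route is rejoined at 10 at the cost of catalyst control.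

Step 22. Closure of the bridged seven-membered ring requires the piperidine to place both bridging bonds axial, so the Michael addition may be slow, and the nitronate may instead lose silanolate by β-elimination or revert by retro-Michael reaction. The fallback closes the same ring through the other bond. It sets out from 27, which is treated with nitromethane and DBU in THF. Intermolecular Michael addition to the dienone β-carbon should give nitromethyl aldehyde F3, whose nitronate adds to the aldehyde (intramolecular Henry reaction; the aldehyde α-centre can epimerise, so both epimers can funnel through) to give cyclic nitro alcohol F4. Silylation with TBSOTf and 2,6-lutidine returns to 31.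

Step 7. The vinylogous epimerisation may stop at an unfavourable cis/trans ratio at the ring fusion, and the result also decides whether step 8 can tell the two enones apart. The fallback sets the ring-fusion hydrogen kinetically, at a stage where only one enone is present. It sets out from 10. Hydrolysis with oxalic acid in wet THF at 0 °C is stopped at 11, which is isolated. Conjugate hydrosilylation of its only enone (Et3SiH, RhCl(PPh3)3 cat., benzene) should give triethylsilyl enol ether F5. Hydrogenation of the remaining ring-fusion alkene (H2, Pd/C, EtOAc), expected by analogy with angular-methyl hydrindenones to deliver hydrogen cis to the methyl, gives cis-fused silyl enol ether F6. Saegusa–Ito oxidation (Pd(OAc)2, MeCN) restores the enone regiospecifically as enone silyl ether F7, and aq. HCl in THF removes the silyl group to rejoin the route at 13.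

Further compounds
F1 | step 6 | N-[(R)-3-(tert-butyldimethylsilyloxy)-2-methylpropyl]-2-diazo-N-(4-methoxybenzyl)acetamide | [N-]=[N+]=CC(=O)N(Cc1ccc(OC)cc1)C[C@@H](C)CO[Si](C)(C)C(C)(C)C
F2 | step 6 | 2-[(R)-3-(tert-butyldimethylsilyloxy)-2-methylpropyl]-6-methoxy-3,8a-dihydrocyclohepta[c]pyrrol-1(2H)-one (8a-H, both epimers) | COC1=CC=C2CN(C[C@@H](C)CO[Si](C)(C)C(C)(C)C)C(=O)C2C=C1
F3 | step 22 | nitromethyl aldehyde: 27 with CH2NO2 added to the enone β-carbon (epimers) | C[C@@H]1CN2C[C@H]3CCC(=O)C(C(CCO[Si](C)(C)C(C)(C)C)=CC(=O)OC)C(C[N+](=O)[O-])[C@@]3(C)[C@H]2C[C@H]1C=O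
F4 | step 22 | cyclic nitro alcohol: 31 with free OH in place of OTBS | [O-][N+](=O)C1C(O)[C@@H]2C[C@H]3N(C[C@@H](CCC(=O)C4C(CCO[Si](C)(C)C(C)(C)C)=CC(=O)OC)[C@@]3(C)C14)C[C@H]2C
F5 | step 7 | triethylsilyl enol ether of the C-6 ketone (C6=C7), C3a=C4 alkene retained, TBS ether on the side chain | C[C@@H](CO[Si](C)(C)C(C)(C)C)CN1CC2=CCC(O[Si](CC)(CC)CC)=CC[C@@]2(C)C1=O
F6 | step 7 | cis-fused triethylsilyl enol ether (3a-H cis to 8a-CH3) | C[C@@H](CO[Si](C)(C)C(C)(C)C)CN1C[C@H]2CCC(O[Si](CC)(CC)CC)=CC[C@@]2(C)C1=O
F7 | step 7 | tert-butyldimethylsilyl ether of 13 | C[C@@H](CO[Si](C)(C)C(C)(C)C)CN1C[C@H]2CCC(=O)C=C[C@@]2(C)C1=O
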